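**Plan**

- Numbering: unit 1 is the 5,7-dihydroxyflavanone (O1 to C8a, ring B C1' to C6'); unit 2 is the 7-methoxyflavanone (O1'' to C8a'', pendant ring C1''' to C6'''). The retrosynthesis cuts, in order: the three benzyl ethers; C4a–C5 of unit 1; C2''–C1'''; the biaryl bond C3'–C8''; O1–C8a and C4–C4a of unit 1.
- Enabling feature: ring A of unit 1 (C4a, C5, C6, C7, C8, C8a) is an unsubstituted acylphloroglucinol. Its C4 carbonyl and its oxygens at C8a, C7 and C5 alternate as in a tetraketide chain C3–C4–C4a–C8a–C8–C7–C6–C5, and O1 already ties C2 to C8a. The chain can therefore be held as a 2-aryl-2,3-dihydropyran-4-one whose enol-ether carbon C4a is nucleophilic and whose C5 end is a ketene masked as a dioxinone.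
- Forward order: the O1/C2/C3/C4/C4a/C8a heterocycle of unit 1 is built as a dihydropyranone on a bromoarene; the unit 2 chromone is made as its 8-boronate; the biaryl is joined; the unit 2 flavanone is completed by aryl addition at C2''; ring A of unit 1 is closed; the benzyl ethers are removed.
- Stereochemistry: C2 comes from asymmetric transfer hydrogenation of a β-keto ester with the (S,S)-ruthenium catalyst and is carried through unchanged. C2'' comes from a palladium/(R)-pyridine-oxazoline aryl conjugate addition. After each centre is set, only near-neutral or acidic steps follow.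

Key step: step 15

Assumption: the C3'–C8'' biaryl axis is taken as rotating freely on the laboratory time scale, since the target carries no axial descriptor. Compounds 1, 7, 12 and 19 are taken as commercial.

**Route**

Step 1
Reactants: 1 1-(3-bromo-4-hydroxyphenyl)ethan-1-one
Product: 2 1-[4-(benzyloxy)-3-bromophenyl]ethan-1-one
Conditions: BnBr, K2CO3, DMF, rt
Reagents that add atoms: benzyl bromide BrCc1ccccc1
Why: Williamson etherification of the phenoxide; the benzyl ether should survive every later base, acid and palladium step and is removed only in the final hydrogenolysis.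

Step 2
Reactants: 2 1-[4-(benzyloxy)-3-bromophenyl]ethan-1-one
Product: 3 ethyl 3-[4-(benzyloxy)-3-bromophenyl]-3-oxopropanoate
Conditions: NaH, (EtO)2CO, THF, reflux; aq. HCl work-up
Reagents that add atoms: diethyl carbonate CCOC(=O)OCC
Why: crossed Claisen condensation of the methyl ketone enolate with non-enolisable diethyl carbonate, driven to completion by deprotonation of the β-keto ester.

Step 3
Reactants: 3 ethyl 3-[4-(benzyloxy)-3-bromophenyl]-3-oxopropanoate
Product: 4 ethyl (3S)-3-[4-(benzyloxy)-3-bromophenyl]-3-hydroxypropanoate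
Conditions: RuCl[(S,S)-TsDPEN](p-cymene) (1 mol%), HCO2H/Et3N (5:2), DMF, 40 °C
Reagents that add atoms: none
Why: Noyori–Ikariya asymmetric transfer hydrogenation of an aryl ketone; the (S,S)-catalyst delivers hydride to the face that turns acetophenone into (S)-1-phenylethanol, which here (aryl ranking above CH2CO2Et) should give the (S)-carbinol that becomes C2 of unit 1, with the aryl bromide and benzyl ether untouched.

Step 4
Reactants: 4 ethyl (3S)-3-[4-(benzyloxy)-3-bromophenyl]-3-hydroxypropanoate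
Product: 5 ethyl (3S)-3-[4-(benzyloxy)-3-bromophenyl]-3-(triethylsilyloxy)propanoate
Conditions: Et3SiCl, imidazole, DMF, 0 °C to rt
Reagents that add atoms: chlorotriethylsilane CC[Si](Cl)(CC)CC
Why: silyl ether protection of the secondary alcohol, which prevents alkoxide formation and retro-aldol cleavage in the two strongly basic steps that follow and is acid-labile enough to come off in step 8.

Step 5
Reactants: 5 ethyl (3S)-3-[4-(benzyloxy)-3-bromophenyl]-3-(triethylsilyloxy)propanoate
Product: 6 (3S)-3-[4-(benzyloxy)-3-bromophenyl]-N-methoxy-N-methyl-3-(triethylsilyloxy)propanamide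
Conditions: MeNH(OMe)·HCl, iPrMgCl, THF, −20 to 0 °C
Reagents that add atoms: N,O-dimethylhydroxylamine hydrochloride CNOC.Cl
Why: Weinreb amide formation by aminolysis of the ester with the magnesium amide made in the flask; the low temperature should leave the β-silyloxy stereocentre untouched.

Step 6
Reactants: 7 2,2,6-trimethyl-4H-1,3-dioxin-4-one
Product: 8 2,2-dimethyl-6-(2-oxopropyl)-4H-1,3-dioxin-4-one
Conditions: LiN(SiMe3)2, THF, −78 °C; AcCl (0.5 equiv), −78 to −20 °C; 1 M HCl work-up
Reagents that add atoms: acetyl chloride CC(=O)Cl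
Why: γ-selective vinylogous Claisen acylation of the lithium dienolate of the dioxinone; half an equivalent of acid chloride is used because the more acidic product consumes a second equivalent of dienolate.

Step 7
Reactants: 6 (3S)-3-[4-(benzyloxy)-3-bromophenyl]-N-methoxy-N-methyl-3-(triethylsilyloxy)propanamide; 8 2,2-dimethyl-6-(2-oxopropyl)-4H-1,3-dioxin-4-one
Product: 9 6-[(6S)-6-[4-(benzyloxy)-3-bromophenyl]-2,4-dioxo-6-(triethylsilyloxy)hexyl]-2,2-dimethyl-4H-1,3-dioxin-4-one
Conditions: 8 (2.2 equiv), LiN(iPr)2 (4.5 equiv), THF, −78 °C; then 6, −78 to −40 °C; 1 M HCl to pH 3, used at once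
Reagents that add atoms: none
Why: Claisen-type C-acylation of the terminal carbon of the keto-dioxinone dianion by the Weinreb amide forms C4–C4a; the chelated tetrahedral intermediate stops over-addition, and the amide base should not attack the aryl bromide or the silyl ether.

Step 8
Reactants: 9 6-[(6S)-6-[4-(benzyloxy)-3-bromophenyl]-2,4-dioxo-6-(triethylsilyloxy)hexyl]-2,2-dimethyl-4H-1,3-dioxin-4-one
Product: 11 6-{[(2S)-2-[4-(benzyloxy)-3-bromophenyl]-4-oxo-3,4-dihydro-2H-pyran-6-yl]methyl}-2,2-dimethyl-4H-1,3-dioxin-4-one, via hydroxy diketo-dioxinone 10 (not isolated)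
Conditions: TFA, wet CH2Cl2, 0 °C to rt
Reagents that add atoms: none
Why: acidic desilylation followed by cyclodehydration of the δ-hydroxy-β-diketone (6-exo-trig hemiketalisation at the distal ketone, then loss of water) gives the 2,3-dihydro-4H-pyran-4-one and forms O1–C8a; under acid this should outrun the base-promoted aldol fold of the diketo-dioxinone, and no bond to C2 is broken.

Step 9
Reactants: 12 1-(2,6-dihydroxy-4-methoxyphenyl)ethan-1-one
Product: 13 1-[2-(benzyloxy)-6-hydroxy-4-methoxyphenyl]ethan-1-one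
Conditions: BnBr (1.05 equiv), K2CO3, acetone, reflux
Reagents that add atoms: benzyl bromide BrCc1ccccc1
Why: Williamson mono-benzylation of a symmetric bis-phenol; after the first alkylation the remaining hydroxyl is hydrogen-bonded to the ketone and much less nucleophilic.

Step 10
Reactants: 13 1-[2-(benzyloxy)-6-hydroxy-4-methoxyphenyl]ethan-1-one
Product: 14 1-[6-(benzyloxy)-2-hydroxy-3-iodo-4-methoxyphenyl]ethan-1-one
Conditions: NIS, TFA (cat.), MeCN, 0 °C to rt
Reagents that add atoms: N-iodosuccinimide O=C1CCC(=O)N1I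
Why: electrophilic aromatic iodination, expected ortho to the free chelated phenol (between OH and OMe) as is usual for 2'-hydroxy-4',6'-dialkoxyacetophenones; this places iodine on the carbon that becomes C8''.

Step 11
Reactants: 14 1-[6-(benzyloxy)-2-hydroxy-3-iodo-4-methoxyphenyl]ethan-1-one
Product: 16 5-(benzyloxy)-8-iodo-7-methoxy-4H-chromen-4-one, via enaminone 15 (not isolated)
Conditions: Me2NCH(OMe)2, toluene, 100 °C; then conc. HCl, CH2Cl2, 40 °C
Reagents that add atoms: N,N-dimethylformamide dimethyl acetal COC(OC)N(C)C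
Why: enaminone condensation at the acetyl methyl group followed by acid-promoted oxa-Michael addition of the phenol and loss of dimethylamine, the standard chromone synthesis from 2'-hydroxyacetophenones.

Step 12
Reactants: 16 5-(benzyloxy)-8-iodo-7-methoxy-4H-chromen-4-one
Product: 17 5-(benzyloxy)-7-methoxy-8-(4,4,5,5-tetramethyl-1,3,2-dioxaborolan-2-yl)-4H-chromen-4-one
Conditions: B2pin2, Pd(dppf)Cl2, KOAc, 1,4-dioxane, 90 °C
Reagents that add atoms: bis(pinacolato)diboron CC1(C)OB(OC1(C)C)B1OC(C)(C)C(C)(C)O1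
Why: Miyaura borylation of the aryl iodide; the heat is applied to the robust achiral chromone so that the thermally labile dioxinone partner never meets these conditions.

Step 13
Reactants: 11 6-{[(2S)-2-[4-(benzyloxy)-3-bromophenyl]-4-oxo-3,4-dihydro-2H-pyran-6-yl]methyl}-2,2-dimethyl-4H-1,3-dioxin-4-one; 17 5-(benzyloxy)-7-methoxy-8-(4,4,5,5-tetramethyl-1,3,2-dioxaborolan-2-yl)-4H-chromen-4-one
Product: 18 5-(benzyloxy)-8-{2-(benzyloxy)-5-[(2S)-6-[(2,2-dimethyl-4-oxo-4H-1,3-dioxin-6-yl)methyl]-4-oxo-3,4-dihydro-2H-pyran-2-yl]phenyl}-7-methoxy-4H-chromen-4-one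
Conditions: Pd(OAc)2, SPhos, K3PO4, toluene/H2O, 50 °C
Reagents that add atoms: none
Why: Suzuki–Miyaura coupling forms the C3'–C8'' bond; a dialkylbiarylphosphine on zerovalent palladium is the usual answer to a tri-ortho-substituted biaryl, and 50 °C stays well below the temperature at which the dioxinone loses acetone.

Step 14
Reactants: 18 5-(benzyloxy)-8-{2-(benzyloxy)-5-[(2S)-6-[(2,2-dimethyl-4-oxo-4H-1,3-dioxin-6-yl)methyl]-4-oxo-3,4-dihydro-2H-pyran-2-yl]phenyl}-7-methoxy-4H-chromen-4-one; 19 [4-(benzyloxy)phenyl]boronic acid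
Product: 20 (2S)-5-(benzyloxy)-2-[4-(benzyloxy)phenyl]-8-{2-(benzyloxy)-5-[(2S)-6-[(2,2-dimethyl-4-oxo-4H-1,3-dioxin-6-yl)methyl]-4-oxo-3,4-dihydro-2H-pyran-2-yl]phenyl}-7-methoxychroman-4-one
Conditions: 19 (2.5 equiv), Pd(OCOCF3)2 (10 mol%), (R)-t-BuPyOx (12 mol%), NH4PF6 (30 mol%), H2O (5 equiv), ClCH2CH2Cl, 50 °C
Reagents that add atoms: none
Why: asymmetric conjugate addition of an arylboronic acid to a chromone under divalent palladium/pyridine-oxazoline catalysis forms C2''–C1'''; the (R)-ligand is chosen because its mirror image is the one that gives (R)-2-arylchromanones, so C2'' should come out (S) under catalyst control, and the C2-unsubstituted chromone should react ahead of the β-alkoxy-β-alkyl enone of the dihydropyranone.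

Step 15
Reactants: 20 (2S)-5-(benzyloxy)-2-[4-(benzyloxy)phenyl]-8-{2-(benzyloxy)-5-[(2S)-6-[(2,2-dimethyl-4-oxo-4H-1,3-dioxin-6-yl)methyl]-4-oxo-3,4-dihydro-2H-pyran-2-yl]phenyl}-7-methoxychroman-4-one
Product: 23 (2S)-2-{4-(benzyloxy)-3-[(2S)-5-(benzyloxy)-2-[4-(benzyloxy)phenyl]-7-methoxy-4-oxochroman-8-yl]phenyl}-5,7-dihydroxychroman-4-one, via acylketene 21 (not isolated), via cyclohexadienone 22 (not isolated)
Conditions: anhydrous degassed toluene (0.005 M), 110 °C
Reagents that add atoms: none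
Why: Proposed new method: retro-[4+2] loss of acetone from the dioxinone unmasks acylketene 21, whose C7 ketone enolises toward C8 to give a dienylketene running C5=C6–C7=C8–C8a=C4a; thermal 6π electrocyclisation (equivalently, attack of the enol-ether carbon C4a on the ketene carbon C5 followed by loss of a C8 proton) forms C4a–C5 and gives dienone 22, which tautomerises to the aromatic 5,7-diol. The closest known reaction types are the thermolysis of dioxinones to acylketenes in biomimetic resorcylate synthesis and the dienylketene ring closure that ends the Danheiser benzannulation; C-acylation of a dihydropyranone enol ether by a tethered acylketene is not established. Ring A closes as a six-membered carbocycle by disrotatory 6π closure, the only reasonable ring size, since bonding of C8 to C5 would give a four-membered ring. No stereocentre is created: C4a of 22 is transient and becomes sp2 on aromatisation, while C2 and C2'' lie outside the reacting array and meet neither acid nor base. The selectivity needed is the Claisen-type fold over the aldol fold, pyrone formation and ketene dimerisation; the dihydropyranone secures it by turning the C4 carbonyl into an unreactive vinylogous ester outside the chain and by having already alkylated the C8a oxygen, and high dilution in dry toluene suppresses bimolecular capture.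

Step 16
Reactants: 23 (2S)-2-{4-(benzyloxy)-3-[(2S)-5-(benzyloxy)-2-[4-(benzyloxy)phenyl]-7-methoxy-4-oxochroman-8-yl]phenyl}-5,7-dihydroxychroman-4-one
Product: 24 (2S)-2-{4-hydroxy-3-[(2S)-5-hydroxy-2-(4-hydroxyphenyl)-7-methoxy-4-oxochroman-8-yl]phenyl}-5,7-dihydroxychroman-4-one
Conditions: H2 (1 atm), Pd/C, EtOAc/MeOH, rt
Reagents that add atoms: none
Why: catalytic hydrogenolysis of the three aryl benzyl ethers under neutral conditions, which should leave the flavanone carbonyls, the methyl ether and both C2 stereocentres intact.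

**Compound list**

1 | 1-(3-bromo-4-hydroxyphenyl)ethan-1-one | CC(=O)c1ccc(O)c(Br)c1 | starting material
2 | 1-[4-(benzyloxy)-3-bromophenyl]ethan-1-one | CC(=O)c1ccc(OCc2ccccc2)c(Br)c1 | intermediate
3 | ethyl 3-[4-(benzyloxy)-3-bromophenyl]-3-oxopropanoate | CCOC(=O)CC(=O)c1ccc(OCc2ccccc2)c(Br)c1 | intermediate
4 | ethyl (3S)-3-[4-(benzyloxy)-3-bromophenyl]-3-hydroxypropanoate | CCOC(=O)C[C@H](O)c1ccc(OCc2ccccc2)c(Br)c1 | intermediate
5 | ethyl (3S)-3-[4-(benzyloxy)-3-bromophenyl]-3-(triethylsilyloxy)propanoate | CCOC(=O)C[C@H](O[Si](CC)(CC)CC)c1ccc(OCc2ccccc2)c(Br)c1 | intermediate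
6 | (3S)-3-[4-(benzyloxy)-3-bromophenyl]-N-methoxy-N-methyl-3-(triethylsilyloxy)propanamide | CON(C)C(=O)C[C@H](O[Si](CC)(CC)CC)c1ccc(OCc2ccccc2)c(Br)c1 | intermediate
7 | 2,2,6-trimethyl-4H-1,3-dioxin-4-one | CC1=CC(=O)OC(C)(C)O1 | starting material
8 | 2,2-dimethyl-6-(2-oxopropyl)-4H-1,3-dioxin-4-one | CC(=O)CC1=CC(=O)OC(C)(C)O1 | intermediate
9 | 6-[(6S)-6-[4-(benzyloxy)-3-bromophenyl]-2,4-dioxo-6-(triethylsilyloxy)hexyl]-2,2-dimethyl-4H-1,3-dioxin-4-one | CC1(C)OC(=O)C=C(CC(=O)CC(=O)C[C@H](O[Si](CC)(CC)CC)c2ccc(OCc3ccccc3)c(Br)c2)O1 | intermediate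
10 | 6-[(6S)-6-[4-(benzyloxy)-3-bromophenyl]-6-hydroxy-2,4-dioxohexyl]-2,2-dimethyl-4H-1,3-dioxin-4-one (formed in the flask) | CC1(C)OC(=O)C=C(CC(=O)CC(=O)C[C@H](O)c2ccc(OCc3ccccc3)c(Br)c2)O1 | intermediate
11 | 6-{[(2S)-2-[4-(benzyloxy)-3-bromophenyl]-4-oxo-3,4-dihydro-2H-pyran-6-yl]methyl}-2,2-dimethyl-4H-1,3-dioxin-4-one | Brc1cc([C@@H]2CC(=O)C=C(CC3=CC(=O)OC(C)(C)O3)O2)ccc1OCc1ccccc1 | intermediate
12 | 1-(2,6-dihydroxy-4-methoxyphenyl)ethan-1-one | COc1cc(O)c(C(C)=O)c(O)c1 | starting material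
13 | 1-[2-(benzyloxy)-6-hydroxy-4-methoxyphenyl]ethan-1-one | COc1cc(O)c(C(C)=O)c(OCc2ccccc2)c1 | intermediate
14 | 1-[6-(benzyloxy)-2-hydroxy-3-iodo-4-methoxyphenyl]ethan-1-one | COc1cc(OCc2ccccc2)c(C(C)=O)c(O)c1I | intermediate
15 | (E)-1-[6-(benzyloxy)-2-hydroxy-3-iodo-4-methoxyphenyl]-3-(dimethylamino)prop-2-en-1-one (formed in the flask) | COc1cc(OCc2ccccc2)c(C(=O)/C=C/N(C)C)c(O)c1I | intermediate
16 | 5-(benzyloxy)-8-iodo-7-methoxy-4H-chromen-4-one | COc1cc(OCc2ccccc2)c2c(=O)ccoc2c1I | intermediate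
17 | 5-(benzyloxy)-7-methoxy-8-(4,4,5,5-tetramethyl-1,3,2-dioxaborolan-2-yl)-4H-chromen-4-one | COc1cc(OCc2ccccc2)c2c(=O)ccoc2c1B1OC(C)(C)C(C)(C)O1 | intermediate
18 | 5-(benzyloxy)-8-{2-(benzyloxy)-5-[(2S)-6-[(2,2-dimethyl-4-oxo-4H-1,3-dioxin-6-yl)methyl]-4-oxo-3,4-dihydro-2H-pyran-2-yl]phenyl}-7-methoxy-4H-chromen-4-one | COc1cc(OCc2ccccc2)c2c(=O)ccoc2c1-c1cc([C@@H]3CC(=O)C=C(CC4=CC(=O)OC(C)(C)O4)O3)ccc1OCc1ccccc1 | intermediate
19 | [4-(benzyloxy)phenyl]boronic acid | OB(O)c1ccc(OCc2ccccc2)cc1 | starting material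
20 | (2S)-5-(benzyloxy)-2-[4-(benzyloxy)phenyl]-8-{2-(benzyloxy)-5-[(2S)-6-[(2,2-dimethyl-4-oxo-4H-1,3-dioxin-6-yl)methyl]-4-oxo-3,4-dihydro-2H-pyran-2-yl]phenyl}-7-methoxychroman-4-one (key-step precursor) | COc1cc(OCc2ccccc2)c2c(c1-c1cc([C@@H]3CC(=O)C=C(CC4=CC(=O)OC(C)(C)O4)O3)ccc1OCc1ccccc1)O[C@H](c1ccc(OCc3ccccc3)cc1)CC2=O | intermediate
21 | acylketene from 20: (2S)-5-(benzyloxy)-2-[4-(benzyloxy)phenyl]-8-{2-(benzyloxy)-5-[(2S)-6-(2,4-dioxobut-3-en-1-yl)-4-oxo-3,4-dihydro-2H-pyran-2-yl]phenyl}-7-methoxychroman-4-one (formed in the flask) | COc1cc(OCc2ccccc2)c2c(c1-c1cc([C@@H]3CC(=O)C=C(CC(=O)C=C=O)O3)ccc1OCc1ccccc1)O[C@H](c1ccc(OCc3ccccc3)cc1)CC2=O | intermediate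
22 | ring-closed dienone tautomer: (2S)-2-{4-(benzyloxy)-3-[(2S)-5-(benzyloxy)-2-[4-(benzyloxy)phenyl]-7-methoxy-4-oxochroman-8-yl]phenyl}-7-hydroxy-2,3-dihydro-4aH-chromene-4,5-dione, C4a unassigned (formed in the flask) | COc1cc(OCc2ccccc2)c2c(c1-c1cc([C@@H]3CC(=O)C4C(=O)C=C(O)C=C4O3)ccc1OCc1ccccc1)O[C@H](c1ccc(OCc3ccccc3)cc1)CC2=O | intermediate
23 | (2S)-2-{4-(benzyloxy)-3-[(2S)-5-(benzyloxy)-2-[4-(benzyloxy)phenyl]-7-methoxy-4-oxochroman-8-yl]phenyl}-5,7-dihydroxychroman-4-one (key-step product) | COc1cc(OCc2ccccc2)c2c(c1-c1cc([C@@H]3CC(=O)c4c(O)cc(O)cc4O3)ccc1OCc1ccccc1)O[C@H](c1ccc(OCc3ccccc3)cc1)CC2=O | intermediate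
24 | (2S)-2-{4-hydroxy-3-[(2S)-5-hydroxy-2-(4-hydroxyphenyl)-7-methoxy-4-oxochroman-8-yl]phenyl}-5,7-dihydroxychroman-4-one | COc1cc(O)c2c(c1-c1cc([C@@H]3CC(=O)c4c(O)cc(O)cc4O3)ccc1O)O[C@H](c1ccc(O)cc1)CC2=O | target

**Step count**

Total: 16 steps. Longest linear sequence: 11 steps (steps 1, 2, 3, 4, 5, 7, 8, 13, 14, 15, 16).

**Steps most likely to fail**

Step 15 (key step).
- What may go wrong: the acylketene may be consumed by dimerisation, or by traces of water (hydration, then decarboxylation to a methyl ketone), faster than C4a bonds to C5. The cross-conjugated enol ether may also be too weak a nucleophile, so that only decomposition is seen.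
- Fallback (known chemistry; ring A of unit 1 is brought in ready-made instead of being folded): it sets out from boronate 17 and rejoins the route at target 24. Commercial 5,7-dihydroxy-4H-chromen-4-one is dibenzylated (BnBr, K2CO3, DMF, 60 °C) to 5,7-bis(benzyloxy)-4H-chromen-4-one F1. Conjugate addition of commercial [4-(benzyloxy)-3-chlorophenyl]boronic acid under the catalyst of step 14 should give (2S)-5,7-bis(benzyloxy)-2-[4-(benzyloxy)-3-chlorophenyl]chroman-4-one F2. Suzuki–Miyaura coupling of F2 with 17 (Pd(OAc)2, SPhos, K3PO4, toluene/H2O, 40 °C) gives the flavanone–chromone biaryl F3. A second conjugate addition, now of 19, gives the pentabenzyl ether of the target F4, and hydrogenolysis as in step 16 gives 24.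

Step 14.
- What may go wrong: aryl transfer to the electron-rich 5,7-dialkoxychromone may be slow enough for protodeboronation of 19 to win. The dihydropyranone enone may be arylated as well, the wet Lewis-acidic medium may erode the dioxinone, and facial control may be lower than on simple chromones.
- Fallback (C2'' is set on the simple fragment before the fragments are joined): it sets out from iodochromone 16 and bromide 11 and rejoins the route at 20. Conjugate addition of 19 to 16 with the same catalyst should give (2S)-5-(benzyloxy)-2-[4-(benzyloxy)phenyl]-8-iodo-7-methoxychroman-4-one F5. Miyaura borylation of 11 (B2pin2, Pd(OAc)2, XPhos, KOAc, 1,4-dioxane, 60 °C) gives the pinacol boronate of the dihydropyranone–dioxinone F6. Coupling of F5 with F6 at room temperature (Pd(OAc)2, SPhos, K3PO4, THF/H2O, short reaction time to spare the flavanone) gives 20.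

Step 13.
- What may go wrong: phosphate may deprotonate the doubly vinylogous CH2 between the two heterocycles of 11, and the resulting anion may stall or divert the catalyst. The doubly ortho-substituted boronate 17 may protodeboronate before the hindered transmetalation.
- Fallback (a base-free organotin coupling in place of the boron/base coupling): it sets out from 16 and 11 and rejoins the route at 18. Stannylation of 16 (Me3SnSnMe3, Pd(PPh3)4, toluene, 100 °C) gives 5-(benzyloxy)-7-methoxy-8-(trimethylstannyl)-4H-chromen-4-one F7. Stille coupling of F7 with 11 (Pd(PtBu3)2, CuI, DMF, 45 °C) gives 18 without added base.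

Further compounds
F1 | step 15 | 5,7-bis(benzyloxy)-4H-chromen-4-one | O=c1ccoc2cc(OCc3ccccc3)cc(OCc3ccccc3)c12
F2 | step 15 | (2S)-5,7-bis(benzyloxy)-2-[4-(benzyloxy)-3-chlorophenyl]chroman-4-one | Clc1cc([C@@H]2CC(=O)c3c(OCc4ccccc4)cc(OCc4ccccc4)cc3O2)ccc1OCc1ccccc1
F3 | step 15 | 5-(benzyloxy)-8-{2-(benzyloxy)-5-[(2S)-5,7-bis(benzyloxy)-4-oxochroman-2-yl]phenyl}-7-methoxy-4H-chromen-4-one | COc1cc(OCc2ccccc2)c2c(=O)ccoc2c1-c1cc([C@@H]3CC(=O)c4c(OCc5ccccc5)cc(OCc5ccccc5)cc4O3)ccc1OCc1ccccc1
F4 | step 15 | (2S)-5-(benzyloxy)-2-[4-(benzyloxy)phenyl]-8-{2-(benzyloxy)-5-[(2S)-5,7-bis(benzyloxy)-4-oxochroman-2-yl]phenyl}-7-methoxychroman-4-one | COc1cc(OCc2ccccc2)c2c(c1-c1cc([C@@H]3CC(=O)c4c(OCc5ccccc5)cc(OCc5ccccc5)cc4O3)ccc1OCc1ccccc1)O[C@H](c1ccc(OCc3ccccc3)cc1)CC2=O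
F5 | step 14 | (2S)-5-(benzyloxy)-2-[4-(benzyloxy)phenyl]-8-iodo-7-methoxychroman-4-one | COc1cc(OCc2ccccc2)c2c(c1I)O[C@H](c1ccc(OCc3ccccc3)cc1)CC2=O
F6 | step 14 | 6-{[(2S)-2-[4-(benzyloxy)-3-(4,4,5,5-tetramethyl-1,3,2-dioxaborolan-2-yl)phenyl]-4-oxo-3,4-dihydro-2H-pyran-6-yl]methyl}-2,2-dimethyl-4H-1,3-dioxin-4-one | CC1(C)OB(OC1(C)C)c1cc([C@@H]2CC(=O)C=C(CC3=CC(=O)OC(C)(C)O3)O2)ccc1OCc1ccccc1
F7 | step 13 | 5-(benzyloxy)-7-methoxy-8-(trimethylstannyl)-4H-chromen-4-one | COc1cc(OCc2ccccc2)c2c(=O)ccoc2c1[Sn](C)(C)C
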